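**Strategy.** Everything rests on closing the cyclopentanone last by joining C10, the ring CH2 next to the C9 ketone, to the carbinol carbon C11 (prostanoid numbering). The key step exploits the beta-ketol of the five-membered ring: in an acyclic diazomethyl ketone, the C11–H bonds of a CH2OTBS group lie next to oxygen and 1,5 to the carbenoid carbon C10. Dirhodium tetraacetate should then give, in one operation, the ring, the protected beta-ketol (no aldol equilibrium, no dehydration) and the C11 stereocentre. The precursor is a trans-alpha,beta-disubstituted gamma-butyrolactone, whose ring oxygen becomes the 11-oxygen; it is opened, silylated and homologated with diazomethane.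

Key step: step 9

Remark: atoms are numbered as in prostanoids (C1 acid carbon to C20), and TBSO stands for tert-butyldimethylsilyloxy. (S)-p-tol-BINAP in step 3 is assigned by analogy with related 4-alkyl butenolides; if a first run showed the opposite sense at C12, the (R)-ligand would be used with no other change.

Step 1
Reactants: 1 (S)-oct-1-en-3-ol
Product: 2 (S)-tert-butyldimethyl(oct-1-en-3-yloxy)silane
Conditions: TBSCl, imidazole, DMF, rt
Reagents that add atoms: tert-butyldimethylsilyl chloride, CC(C)(C)[Si](C)(C)Cl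
Why: Standard silylation of a secondary allylic alcohol; the C15 stereocentre comes from 1 and is not touched.

Step 2
Reactants: 2 (S)-tert-butyldimethyl(oct-1-en-3-yloxy)silane; 3 4-bromofuran-2(5H)-one
Product: 5 4-[(3S)-3-(TBSO)octyl]furan-2(5H)-one, via alkylborane 4 (not isolated)
Conditions: 9-BBN, THF, 0 °C → rt; then 3, PdCl2(dppf) (5 mol %), K3PO4 (aq), DMF, rt → 50 °C
Reagents that add atoms: none
Why: Anti-Markovnikov hydroboration of the terminal alkene followed by B-alkyl Suzuki–Miyaura coupling with the vinylogous acyl bromide 3 should form the C12–C13 bond without affecting C15.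

Step 3
Reactants: 5 4-[(3S)-3-(TBSO)octyl]furan-2(5H)-one
Product: 6 (4R)-4-[(3S)-3-(TBSO)octyl]dihydrofuran-2(3H)-one
Conditions: Cu(OAc)2 (5 mol %), (S)-p-tol-BINAP (5 mol %), (MeO)2MeSiH, t-BuOH, toluene, 0 °C → rt
Reagents that add atoms: none
Why: Asymmetric copper hydride conjugate reduction of a beta-substituted butenolide; the chiral bisphosphine selects the face of C12 under catalyst control (C15 is remote) and should set 12R.

Step 4
Reactants: 7 heptane-1,7-diol
Product: 8 7-(benzyloxy)heptan-1-ol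
Conditions: NaH (1 equiv), BnBr (1 equiv), excess 7, THF/DMF, 0 °C → rt
Reagents that add atoms: benzyl bromide, BrCc1ccccc1
Why: Williamson ether synthesis with excess diol should favour the mono-benzyl ether.

Step 5
Reactants: 8 7-(benzyloxy)heptan-1-ol
Product: 9 benzyl 7-iodoheptyl ether
Conditions: I2, PPh3, imidazole, CH2Cl2, 0 °C → rt
Reagents that add atoms: iodine, II
Why: Appel-type iodination of a primary alcohol.

Step 6
Reactants: 6 (4R)-4-[(3S)-3-(TBSO)octyl]dihydrofuran-2(3H)-one; 9 benzyl 7-iodoheptyl ether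
Product: 11 (3R,4R)-3-[7-(benzyloxy)heptyl]-4-[(3S)-3-(TBSO)octyl]dihydrofuran-2(3H)-one, via lithium enolate 10 (not isolated)
Conditions: LiN(iPr)2, THF, –78 °C; then 9, DMPU, –78 → –30 °C
Reagents that add atoms: none
Why: Lactone enolate alkylation; the iodide should approach anti to the C12 side chain, setting C8 (8R) trans to C12.

Step 7
Reactants: 11 (3R,4R)-3-[7-(benzyloxy)heptyl]-4-[(3S)-3-(TBSO)octyl]dihydrofuran-2(3H)-one
Product: 14 (2R,3R,6S)-2-[7-(benzyloxy)heptyl]-6-(TBSO)-3-[(TBSO)methyl]undecanoic acid, via potassium hydroxy carboxylate 12 (not isolated), via bis-silyl derivative 13 (not isolated)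
Conditions: KOH, MeOH/H2O, rt, evaporate; TBSCl, imidazole, DMF, rt; K2CO3, MeOH/THF/H2O, rt; KHSO4 (aq) to pH 4
Reagents that add atoms: potassium hydroxide, [K+].[OH-]; tert-butyldimethylsilyl chloride, CC(C)(C)[Si](C)(C)Cl
Why: Saponification by acyl–oxygen cleavage, silylation of the salt without acidification, and selective hydrolysis of the labile silyl ester should give the acid with C11–O protected, so it cannot relactonise.

Step 8
Reactants: 14 (2R,3R,6S)-2-[7-(benzyloxy)heptyl]-6-(TBSO)-3-[(TBSO)methyl]undecanoic acid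
Product: 16 (3R,4R,7S)-3-[7-(benzyloxy)heptyl]-1-diazo-7-(TBSO)-4-[(TBSO)methyl]dodecan-2-one, via mixed carbonic anhydride 15 (not isolated)
Conditions: i-BuOCOCl, N-methylmorpholine, THF, –15 °C; then CH2N2, Et2O, 0 °C → rt
Reagents that add atoms: diazomethane, C=[N+]=[N-]
Why: Acylation of diazomethane by a mixed anhydride (first stage of an Arndt–Eistert sequence) introduces C10 under conditions that form no ketene and should not epimerise C8.

Step 9
Reactants: 16 (3R,4R,7S)-3-[7-(benzyloxy)heptyl]-1-diazo-7-(TBSO)-4-[(TBSO)methyl]dodecan-2-one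
Product: 17 (2R,3R,4R)-2-[7-(benzyloxy)heptyl]-4-(TBSO)-3-[(3S)-3-(TBSO)octyl]cyclopentan-1-one
Conditions: Rh2(OAc)4 (1 mol %), CH2Cl2, rt, slow addition of 16 at high dilution
Reagents that add atoms: none
Why: Dirhodium tetraacetate expels N2 from 16 to give an electrophilic rhodium carbenoid at C10, which inserts in a concerted but asynchronous, hydride-transfer-like manner into a C11–H bond five atoms away, so that the C10–C11 bond and the cyclopentanone form together. The closest known reaction type is the Rh2(OAc)4-catalysed intramolecular 1,5 C–H insertion of alpha-diazo ketones to cyclopentanones, with its known preference for C–H bonds next to an ether oxygen; here it serves as a neutral surrogate of an intramolecular aldol addition. The one ring closes as a 1,5-insertion through a six-centre chair-like transition state made of C10, C9, C8, C12, C11 and the migrating hydrogen. The new stereocentre C11 is controlled by the fixed C12 and C8 centres: with both side chains and the OTBS group pseudo-equatorial in the chair, the 11,12-trans (11R) silyl ether should result. The step needs site selectivity among three 1,5-related methylene groups (C11, C13 and C6) and chemoselectivity against oxonium ylide formation; the oxygen lone pair makes the C11–H bonds the most hydridic, and the bulky, weakly basic silyl ether oxygen disfavours ylide formation. The neutral conditions should leave the beta-silyloxy ketone, the benzyl ether and the C8 centre untouched.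

Step 10
Reactants: 17 (2R,3R,4R)-2-[7-(benzyloxy)heptyl]-4-(TBSO)-3-[(3S)-3-(TBSO)octyl]cyclopentan-1-one
Product: 18 (2R,3R,4R)-2-(7-hydroxyheptyl)-4-(TBSO)-3-[(3S)-3-(TBSO)octyl]cyclopentan-1-one
Conditions: H2 (1 atm), 10% Pd/C, EtOAc, rt
Reagents that add atoms: none
Why: Hydrogenolysis of the benzyl ether under neutral conditions; the molecule has no alkene, and the ketone and silyl ethers should survive.

Step 11
Reactants: 18 (2R,3R,4R)-2-(7-hydroxyheptyl)-4-(TBSO)-3-[(3S)-3-(TBSO)octyl]cyclopentan-1-one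
Product: 20 7-[(1R,2R,3R)-3-(TBSO)-2-[(3S)-3-(TBSO)octyl]-5-oxocyclopentyl]heptanoic acid, via aldehyde 19 (not isolated)
Conditions: TEMPO (20 mol %), PhI(OAc)2 (2.2 equiv), MeCN/H2O, rt
Reagents that add atoms: water, O
Why: Oxoammonium-mediated oxidation of the primary alcohol through the aldehyde hydrate to the acid, under near-neutral conditions that should not eliminate the beta-silyloxy ketone.

Step 12
Reactants: 20 7-[(1R,2R,3R)-3-(TBSO)-2-[(3S)-3-(TBSO)octyl]-5-oxocyclopentyl]heptanoic acid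
Product: 21 13,14-dihydro-PGE1
Conditions: HF·pyridine, MeCN, 0 °C → rt
Reagents that add atoms: none
Why: Fluoride-mediated cleavage of both secondary silyl ethers in a buffered, weakly acidic medium should free the beta-ketol without dehydration.

**Compound list**

1 | (S)-oct-1-en-3-ol | CCCCC[C@H](O)C=C | starting material
2 | (S)-tert-butyldimethyl(oct-1-en-3-yloxy)silane | CCCCC[C@H](O[Si](C)(C)C(C)(C)C)C=C | intermediate
3 | 4-bromofuran-2(5H)-one | BrC1=CC(=O)OC1 | starting material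
4 | 9-[(3R)-3-(TBSO)octyl]-9-borabicyclo[3.3.1]nonane (C15 unchanged in space; the descriptor changes because boron ranks below carbon) | CCCCC[C@H](O[Si](C)(C)C(C)(C)C)CCB1C2CCCC1CCC2 | intermediate
5 | 4-[(3S)-3-(TBSO)octyl]furan-2(5H)-one | CCCCC[C@H](O[Si](C)(C)C(C)(C)C)CCC1=CC(=O)OC1 | intermediate
6 | (4R)-4-[(3S)-3-(TBSO)octyl]dihydrofuran-2(3H)-one | CCCCC[C@H](O[Si](C)(C)C(C)(C)C)CC[C@H]1COC(=O)C1 | intermediate
7 | heptane-1,7-diol | OCCCCCCCO | starting material
8 | 7-(benzyloxy)heptan-1-ol | OCCCCCCCOCc1ccccc1 | intermediate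
9 | benzyl 7-iodoheptyl ether | ICCCCCCCOCc1ccccc1 | intermediate
10 | lithium enolate of lactone 6 | CCCCC[C@H](O[Si](C)(C)C(C)(C)C)CC[C@H]1COC(O[Li])=C1 | intermediate
11 | (3R,4R)-3-[7-(benzyloxy)heptyl]-4-[(3S)-3-(TBSO)octyl]dihydrofuran-2(3H)-one | CCCCC[C@H](O[Si](C)(C)C(C)(C)C)CC[C@H]1COC(=O)[C@@H]1CCCCCCCOCc1ccccc1 | intermediate
12 | potassium (2R,3R,6S)-2-[7-(benzyloxy)heptyl]-3-(hydroxymethyl)-6-(TBSO)undecanoate | CCCCC[C@H](O[Si](C)(C)C(C)(C)C)CC[C@@H](CO)[C@@H](CCCCCCCOCc1ccccc1)C(=O)[O-].[K+] | intermediate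
13 | tert-butyldimethylsilyl (2R,3R,6S)-2-[7-(benzyloxy)heptyl]-6-(TBSO)-3-[(TBSO)methyl]undecanoate | CCCCC[C@H](O[Si](C)(C)C(C)(C)C)CC[C@@H](CO[Si](C)(C)C(C)(C)C)[C@@H](CCCCCCCOCc1ccccc1)C(=O)O[Si](C)(C)C(C)(C)C | intermediate
14 | (2R,3R,6S)-2-[7-(benzyloxy)heptyl]-6-(TBSO)-3-[(TBSO)methyl]undecanoic acid | CCCCC[C@H](O[Si](C)(C)C(C)(C)C)CC[C@@H](CO[Si](C)(C)C(C)(C)C)[C@@H](CCCCCCCOCc1ccccc1)C(=O)O | intermediate
15 | isobutyl carbonic mixed anhydride of acid 14 | CCCCC[C@H](O[Si](C)(C)C(C)(C)C)CC[C@@H](CO[Si](C)(C)C(C)(C)C)[C@@H](CCCCCCCOCc1ccccc1)C(=O)OC(=O)OCC(C)C | intermediate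
16 | (3R,4R,7S)-3-[7-(benzyloxy)heptyl]-1-diazo-7-(TBSO)-4-[(TBSO)methyl]dodecan-2-one | CCCCC[C@H](O[Si](C)(C)C(C)(C)C)CC[C@@H](CO[Si](C)(C)C(C)(C)C)[C@@H](CCCCCCCOCc1ccccc1)C(=O)C=[N+]=[N-] | intermediate
17 | (2R,3R,4R)-2-[7-(benzyloxy)heptyl]-4-(TBSO)-3-[(3S)-3-(TBSO)octyl]cyclopentan-1-one | CCCCC[C@H](O[Si](C)(C)C(C)(C)C)CC[C@H]1[C@H](O[Si](C)(C)C(C)(C)C)CC(=O)[C@@H]1CCCCCCCOCc1ccccc1 | intermediate
18 | (2R,3R,4R)-2-(7-hydroxyheptyl)-4-(TBSO)-3-[(3S)-3-(TBSO)octyl]cyclopentan-1-one | CCCCC[C@H](O[Si](C)(C)C(C)(C)C)CC[C@H]1[C@H](O[Si](C)(C)C(C)(C)C)CC(=O)[C@@H]1CCCCCCCO | intermediate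
19 | 7-[(1R,2R,3R)-3-(TBSO)-2-[(3S)-3-(TBSO)octyl]-5-oxocyclopentyl]heptanal | CCCCC[C@H](O[Si](C)(C)C(C)(C)C)CC[C@H]1[C@H](O[Si](C)(C)C(C)(C)C)CC(=O)[C@@H]1CCCCCCC=O | intermediate
20 | 7-[(1R,2R,3R)-3-(TBSO)-2-[(3S)-3-(TBSO)octyl]-5-oxocyclopentyl]heptanoic acid | CCCCC[C@H](O[Si](C)(C)C(C)(C)C)CC[C@H]1[C@H](O[Si](C)(C)C(C)(C)C)CC(=O)[C@@H]1CCCCCCC(=O)O | intermediate
21 | 13,14-dihydro-PGE1, 7-[(1R,2R,3R)-3-hydroxy-2-[(3S)-3-hydroxyoctyl]-5-oxocyclopentyl]heptanoic acid | CCCCC[C@H](O)CC[C@H]1[C@H](O)CC(=O)[C@@H]1CCCCCCC(=O)O | target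

**Step count and risks**

Total steps: 12. Longest linear sequence: 10 (steps 1–3 and 6–12).

Most likely to fail:

1. Step 9. The carbenoid may insert at the unactivated C13–H or C6–H bonds, may abstract hydride from C11 without closing the C–C bond, or may show poor facial selectivity at C11. Fallback (from 16, back at 17): the ring is closed by an aldol-type addition with C10 as a regiodefined enolate. HBr (Et2O, –20 °C) converts 16 into the bromomethyl ketone (3R,4R,7S)-3-[7-(benzyloxy)heptyl]-1-bromo-7-(TBSO)-4-[(TBSO)methyl]dodecan-2-one F1. HF·pyridine buffered with pyridine (THF, 0 °C) removes only the primary silyl ether to give the hydroxy bromo ketone F2. Dess–Martin periodinane (NaHCO3, CH2Cl2) gives the bromo keto aldehyde F3. SmI2 (THF, –78 °C) reduces the C–Br bond to a samarium enolate at C10, which adds to the C11 aldehyde in an intramolecular Reformatsky-type reaction to give the 11-hydroxy cyclopentanone F4. TBSCl, imidazole, DMF then returns to 17.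

2. Step 6. The unactivated primary iodide may alkylate the lactone enolate slowly, with proton exchange and double alkylation. Fallback (from 6, back at 11): enolate 10 is alkylated with the far more reactive allyl bromide to give the trans allyl lactone (3R,4R)-3-allyl-4-[(3S)-3-(TBSO)octyl]dihydrofuran-2(3H)-one F5. Cross metathesis with benzyl hex-5-enyl ether (second-generation Hoveyda–Grubbs catalyst, CH2Cl2, 40 °C) gives the alkene F6. Homogeneous hydrogenation with RhCl(PPh3)3 and H2 (benzene/EtOH) saturates the alkene without cleaving the benzyl ether and gives 11.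

3. Step 7. The hydroxyl may attack the silyl ester during silylation, or the product may relactonise on acidification. Fallback (from 11, back at 16): Me3Al and MeNH(OMe)·HCl (CH2Cl2, 0 °C) open the lactone to the hydroxy N-methoxy-N-methyl amide F7. TBSCl and imidazole give the silyl ether F8. MeMgBr (THF, 0 °C) gives the methyl ketone F9. LiN(SiMe3)2 and CF3CO2CH2CF3 (THF, –78 °C) acylate the methyl side to give the trifluoroacetyl ketone F10. MsN3, Et3N and H2O in MeCN (deacylative Regitz diazo transfer) then give 16, which also avoids diazomethane.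

**Further compounds**

F1 | step 9 | (3R,4R,7S)-3-[7-(benzyloxy)heptyl]-1-bromo-7-(TBSO)-4-[(TBSO)methyl]dodecan-2-one | CCCCC[C@H](O[Si](C)(C)C(C)(C)C)CC[C@@H](CO[Si](C)(C)C(C)(C)C)[C@@H](CCCCCCCOCc1ccccc1)C(=O)CBr
F2 | step 9 | (3R,4R,7S)-3-[7-(benzyloxy)heptyl]-1-bromo-4-(hydroxymethyl)-7-(TBSO)dodecan-2-one | CCCCC[C@H](O[Si](C)(C)C(C)(C)C)CC[C@@H](CO)[C@@H](CCCCCCCOCc1ccccc1)C(=O)CBr
F3 | step 9 | (2R,3R)-3-[7-(benzyloxy)heptyl]-5-bromo-4-oxo-2-[(3S)-3-(TBSO)octyl]pentanal | CCCCC[C@H](O[Si](C)(C)C(C)(C)C)CC[C@@H](C=O)[C@@H](CCCCCCCOCc1ccccc1)C(=O)CBr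
F4 | step 9 | (2R,3R,4R)-2-[7-(benzyloxy)heptyl]-4-hydroxy-3-[(3S)-3-(TBSO)octyl]cyclopentan-1-one | CCCCC[C@H](O[Si](C)(C)C(C)(C)C)CC[C@H]1[C@H](O)CC(=O)[C@@H]1CCCCCCCOCc1ccccc1
F5 | step 6 | (3R,4R)-3-allyl-4-[(3S)-3-(TBSO)octyl]dihydrofuran-2(3H)-one | CCCCC[C@H](O[Si](C)(C)C(C)(C)C)CC[C@H]1COC(=O)[C@@H]1CC=C
F6 | step 6 | (3R,4R)-3-[(E)-7-(benzyloxy)hept-2-enyl]-4-[(3S)-3-(TBSO)octyl]dihydrofuran-2(3H)-one | CCCCC[C@H](O[Si](C)(C)C(C)(C)C)CC[C@H]1COC(=O)[C@@H]1C/C=C/CCCCOCc1ccccc1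
F7 | step 7 | (2R,3R,6S)-2-[7-(benzyloxy)heptyl]-3-(hydroxymethyl)-N-methoxy-N-methyl-6-(TBSO)undecanamide | CCCCC[C@H](O[Si](C)(C)C(C)(C)C)CC[C@@H](CO)[C@@H](CCCCCCCOCc1ccccc1)C(=O)N(C)OC
F8 | step 7 | (2R,3R,6S)-2-[7-(benzyloxy)heptyl]-N-methoxy-N-methyl-6-(TBSO)-3-[(TBSO)methyl]undecanamide | CCCCC[C@H](O[Si](C)(C)C(C)(C)C)CC[C@@H](CO[Si](C)(C)C(C)(C)C)[C@@H](CCCCCCCOCc1ccccc1)C(=O)N(C)OC
F9 | step 7 | (3R,4R,7S)-3-[7-(benzyloxy)heptyl]-7-(TBSO)-4-[(TBSO)methyl]dodecan-2-one | CCCCC[C@H](O[Si](C)(C)C(C)(C)C)CC[C@@H](CO[Si](C)(C)C(C)(C)C)[C@@H](CCCCCCCOCc1ccccc1)C(C)=O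
F10 | step 7 | (5R,6R,9S)-5-[7-(benzyloxy)heptyl]-1,1,1-trifluoro-9-(TBSO)-6-[(TBSO)methyl]tetradecane-2,4-dione | CCCCC[C@H](O[Si](C)(C)C(C)(C)C)CC[C@@H](CO[Si](C)(C)C(C)(C)C)[C@@H](CCCCCCCOCc1ccccc1)C(=O)CC(=O)C(F)(F)F
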